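The constants stand for no real mixture; the result is computed.

**The question.** How much target stands at the end of each flask when the charge of starting material is raised and the charge of coupling partner is held?

* [target] at the end for north, south-east, south-west, north-east, west, in this order
* the course of these numbers from the first flask to the last (hardly changes / rises all the way / rises, then falls / falls, then rises / falls all the way)

| flask | starting material | coupling partner | initiator | time |
|---|---|---|---|---|
| north | 0.12 M | 0.440 M | 20 mM | 2.5 min |
| south-east | 0.20 M | 0.440 M | 20 mM | 2.5 min |
| south-west | 0.25 M | 0.440 M | 20 mM | 2.5 min |
| north-east | 0.40 M | 0.440 M | 20 mM | 2.5 min |
| west | 0.60 M | 0.440 M | 20 mM | 2.5 min |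

    initiator → 2 initiating radical (k1 = 2.65 × 10⁻⁵ s⁻¹)
    starting material + initiating radical → capped initiator + first chain carrier (k2 = 1.09 × 10⁶ M⁻¹ s⁻¹)
    coupling partner + first chain carrier → target + second chain carrier (k3 = 1.33 × 10⁵ M⁻¹ s⁻¹)
    starting material + second chain carrier → by-product + first chain carrier (k4 = 87700 M⁻¹ s⁻¹)
    2 first chain carrier → ended chains (k5 = 2.7 × 10⁷ M⁻¹ s⁻¹)
    starting material + target → side product (k6 = 0.0112 M⁻¹ s⁻¹)
    coupling partner → decomposed reagent (k7 = 0.00169 s⁻¹)

- in percentages every species weighs as the starting material in it: one ended chains or side product counts as two
- two of one species on the left: rate k times its square, two consumed each time
- "hardly changes" means that all values lie within two and a half points (for a concentration: within two and a half percent of the largest)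
- run time (north): 2.5 min

**Main cycle.** The coupling step and the step that regenerates the first chain carrier form a radical chain. Each round spends one coupling partner and one starting material and leaves one target. Taken by itself, this cycle gives the lesser charge as target, the limiting reagent being the starting material up to 0.40 M and the coupling partner at 0.60 M.

**Carrier level.** The initiator has a half-life of 7.3 h, far longer than the 2.5 min run, so initiation stays steady. Setting initiation equal to termination gives c(first chain carrier) = 1.40 × 10⁻⁷ M. The coupling partner therefore falls pseudo-first-order with constant 0.0186 s⁻¹, a half-life of 37.3 s, which is shorter than the run.

**Reagent decomposition.** The coupling partner also decomposes, so the total loss constant becomes 0.0203 s⁻¹, and the chain receives 91.6% of what is lost. This gives the chain budget, the target-forming turnover that the coupling partner can support within the run while starting material lasts: 0.384 M.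

**Side step.** Each side product costs one target and one starting material, and this loss is reckoned as a correction. North, south-east and south-west are charged below the budget, so their target follows the charge, less a correction. In north the chain, at its initial rate, turns over the charge of starting material in about 14.6 s, which is shorter than the run, so the side step is reckoned for that time alone. Integrating the falling starting material against the rising target, and counting each side turn twice because it also takes a starting material that would have become target, gives a shortfall of 7.87 × 10⁻⁴ M in north and a target of 119 mM. The same reckoning gives 196 mM for south-east and 243 mM for south-west.

West is charged above the budget. After a time 49.3 s, the side step acts on about the budget of target and the excess of starting material, which costs 0.0936 M and leaves 291 mM. North-east, close to the budget, is estimated at 0.356 M, with both partners at half its charge for that same time. This estimate stands above west, so the course reckoned is rises, then falls.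

**The forecast.** The forecast gives 0.119 M, 0.195 M, 0.24 M, 0.345 M and 0.293 M, with the course rises, then falls, holding that in the richest flask “the slow side reaction eats about 0.09 M of target”.

**The result.** The simulation gives 0.119 M, 0.195 M, 0.240 M, 0.344 M and 0.294 M, with the course rises, then falls. The deciding comparison is charge against budget: north holds 0.12 M against 0.384 M and ends with 0% of its starting material and 56.2% of its coupling partner. West holds 0.60 M and ends with 20.9% of its starting material, 4.77% of its coupling partner and 0.384 M of by-product, while the row turns at a starting material concentration of 0.42 M.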